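All runs are calculated for an exercise, and the scatter is random.

**The question.** Monomer units per chain begun is the number you asked me for quickly, for south-east and west at the end, and your hunch stands as the forecast below.

| flask | free monomer | initiator | impurity | remark | time |
|---|---|---|---|---|---|
| epsilon | 0.40 M (fed, over 2.0 h) | 0.93 mM | 0.34 mM | run made earlier; the fed solution adds 0.10 times the starting volume |  |
| eta | 0.40 M (fed, over 2.0 h) | 2.1 mM | 0.34 mM | run made earlier; the fed solution adds 0.10 times the starting volume |  |
| south-east | 0.40 M (fed, over 2.0 h) | 3.2 mM | 0.34 mM | the fed solution adds 0.10 times the starting volume | 5.0 d |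
| west | 0.40 M (fed, over 2.0 h) | 1.5 mM | 0.34 mM | the fed solution adds 0.10 times the starting volume | 5.0 d |

| run | time / d | monomer in chains / % | free monomer / % |
|---|---|---|---|
| epsilon | 0.208 | 20.6 | 79.1 |
| epsilon | 0.333 | 28.9 | 70.6 |
| epsilon | 0.500 | 31.2 | 68.8 |
| epsilon | 0.833 | 32.1 | 68.6 |
| epsilon | 1.67 | 31.8 | 68.5 |
| epsilon | 2.50 | 31.5 | 68.4 |
| eta | 0.208 | 40.0 | 59.9 |
| eta | 0.333 | 47.5 | 53.2 |
| eta | 0.500 | 48.6 | 50.8 |
| eta | 0.833 | 49.5 | 50.3 |
| eta | 1.67 | 49.6 | 50.0 |
| eta | 2.50 | 49.5 | 49.8 |

(readings scatter by 0.3 percentage points)

- which of the two ends with the longer chains by the average number of monomer units in a chain (chains begun, living or dead) ("neither" if they lie within 10%) (south-east / west / neither)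
- average number of monomer units in a chain (chains begun, living or dead) at the end, south-east
- average number of monomer units in a chain (chains begun, living or dead) at the end, west

- charges are per starting volume, the dose included; the dosed solution carries all of it
- the average divides the monomer in chains by the number of chains begun, living and dead together
- the earlier runs do not show the number of chains; that part of a forecast is a guess

**The readings.** Free monomer in epsilon reads 68.8% at 0.500 d and 68.4% at 2.50 d, and eta flattens in the same way. Both runs therefore stop with free monomer left, a dead-end polymerisation.

**My reckoning.** The runs do not show the chains, so I guess that each impurity removes one initiator and that every other initiator begins a chain. Chains begun then equal the net initiator, the initiator charge minus the impurity charge, which is 1.16 mM in west and 2.86 mM in south-east. On that guess, the last readings give 214 units in epsilon, with 0.590 mM net, and 112 in eta, with 1.76 mM net. Read on that guess, length between epsilon and eta falls as net initiator to the power 0.586. I commit to 144 units for west and 84.6 for south-east.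

**Your forecast.** It names west, with 83 for south-east and 125 for west, and says “I take chains as between I and I minus impurity”. We differ on west, where my figure is higher.

**The flask.** West gives 145 and south-east 82.8, so west ends longer.

    free monomer + initiator → living end + monomer in chains (k = 3.84 × 10⁻⁴ L mol⁻¹ s⁻¹)
    free monomer + living end → monomer in chains + living end, rate k2*[living end]*[free monomer] (k = 0.0687 L mol⁻¹ s⁻¹)
    living end + monomer in chains → dead end B (k = 0.00158 L mol⁻¹ s⁻¹)
    initiator + impurity → spent initiator A (k = 654 L mol⁻¹ s⁻¹)

**Where we part.** West ends with 42.0% monomer in chains, beside the 41.5 % converted in the forecast. Over the net 1.16 mM of west, that amount gives 145 units, while the forecast's chains for west run from 1.2 to 1.5 mM. The neighbouring flask is west with 0.0026 M of initiator, so its net initiator is 2.26 mM. With 54.4% monomer in chains, the same division gives 96.3 units, and the flask gives 96.3.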